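**Retrosynthetic overview**
- Ring A is a pentasubstituted benzene. C1–OMe and C3–OH sit meta to each other across the only ring hydrogen (C2–H), and C4, C5 and C6 carry three adjacent carbon chains (4-hydroxybenzyl, CH2CH2–ring B, 4-hydroxybenzyl). A 1,3-dioxygenated cyclohexa-1,3-diene and an unsymmetrical alkyne map onto exactly this pattern.
- Endgame: the four outer phenols are masked as benzyl ethers. The C6 benzylic CH2 is carried as C=O, so the C6 substituent is an aroyl group.
- Key disconnection: C4–C5 and C1–C6 of ring A. This gives a diene holding C1–C4 plus a CH2CH2 bridge (lost as ethylene) and an aryl ynone holding C5 and C6.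
- Diene: 3-methoxycyclohexenone, α′-benzylation, O-silylation. Ynone: bisphenol F, ortho-formylation, CHO → CH2Br, a C3 propargyl unit, aroylation of the terminal alkyne.
- Ring order: ring B and the three 4-oxygenated benzyl rings are bought as arenes. Ring A is the only ring built, and it is built last (step 9).

Key step: step 9

Remark: the target has no stereocentre. Compounds 15, 18 and 21 form as racemates and their stereocentres are erased in steps 8, 9 and 10. Ring A is numbered C1 (OMe), C2 (H), C3 (OH), C4, C5, C6 throughout.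

**Step 1**
Reactants: 1 bisphenol F (4,4'-methylenediphenol)
Product: 2 2-hydroxy-5-(4-hydroxybenzyl)benzaldehyde
Conditions: MgCl2 (1.0 equiv), Et3N (2.5 equiv), (CH2O)n (2.2 equiv CH2O), MeCN, reflux; 1 M HCl work-up; chromatography, unreacted 1 recycled
Reagents that add atoms: paraformaldehyde (as formaldehyde), C=O
Why: Magnesium-mediated ortho-formylation of phenols (Casnati–Skattebøl reaction) delivers formaldehyde inside the magnesium phenoxide chelate to the carbon next to OH (para is blocked by the CH2 bridge), a second formaldehyde oxidises the benzylic alkoxide to the aldehyde by hydride transfer, and the deliberately short measure of reagents should stop most material after one of the two equivalent rings has reacted, the components being separable by polarity.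

**Step 2**
Reactants: 2 2-hydroxy-5-(4-hydroxybenzyl)benzaldehyde
Product: 3 2-(benzyloxy)-5-[4-(benzyloxy)benzyl]benzaldehyde
Conditions: BnBr (2.4 equiv), K2CO3 (3 equiv), DMF, 60 °C
Reagents that add atoms: benzyl bromide, BrCc1ccccc1
Why: Williamson ether synthesis, in which both phenoxides (including the hydrogen-bonded one next to the aldehyde) are alkylated by the reactive benzylic bromide in a dipolar aprotic solvent while the non-enolisable aldehyde is inert to carbonate.

**Step 3**
Reactants: 3 2-(benzyloxy)-5-[4-(benzyloxy)benzyl]benzaldehyde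
Product: 4 {2-(benzyloxy)-5-[4-(benzyloxy)benzyl]phenyl}methanol
Conditions: NaBH4, THF–MeOH, 0 °C
Reagents that add atoms: none
Why: Borohydride reduction of an aromatic aldehyde to the benzylic alcohol, to which aryl benzyl ethers and the diarylmethane unit are inert.

**Step 4**
Reactants: 4 {2-(benzyloxy)-5-[4-(benzyloxy)benzyl]phenyl}methanol
Product: 5 1-(benzyloxy)-4-[4-(benzyloxy)benzyl]-2-(bromomethyl)benzene
Conditions: PBr3 (0.4 equiv), CH2Cl2, 0 °C; aqueous NaHCO3 wash, used without chromatography
Reagents that add atoms: phosphorus tribromide, BrP(Br)Br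
Why: SN2 displacement by bromide of the phosphite ester formed from the primary benzylic alcohol and PBr3, run cold so that the aryl benzyl ethers are not attacked.

**Step 5**
Reactants: 5 1-(benzyloxy)-4-[4-(benzyloxy)benzyl]-2-(bromomethyl)benzene; 6 1-(trimethylsilyl)propyne
Product: 9 1-(benzyloxy)-4-[4-(benzyloxy)benzyl]-2-(but-3-yn-1-yl)benzene, via 3-(trimethylsilyl)prop-2-ynyllithium 7 (not isolated), via silylated butyne 8 (not isolated)
Conditions: 6 (1.3 equiv), n-BuLi (1.25 equiv), THF, −78 °C, 1 h; 5, −78 °C → rt; then MeOH, K2CO3 (0.3 equiv), rt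
Reagents that add atoms: none
Why: Alkylation of a propargyl anion equivalent, in which lithiated 1-(trimethylsilyl)propyne attacks the benzylic bromide through its CH2 terminus (the silyl group blocks the acetylenic end and disfavours allene formation), followed in the same flask by carbonate-catalysed methanolysis of the alkynyl C–Si bond to free the terminal alkyne.

**Step 6**
Reactants: 9 1-(benzyloxy)-4-[4-(benzyloxy)benzyl]-2-(but-3-yn-1-yl)benzene; 10 4-(benzyloxy)benzoyl chloride
Product: 11 1-[4-(benzyloxy)phenyl]-5-{2-(benzyloxy)-5-[4-(benzyloxy)benzyl]phenyl}pent-2-yn-1-one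
Conditions: PdCl2(PPh3)2 (2 mol %), CuI (4 mol %), Et3N (1.5 equiv), THF, rt
Reagents that add atoms: none
Why: Acyl Sonogashira coupling, in which oxidative addition of the aroyl chloride to zerovalent palladium formed in situ, transmetallation from the copper acetylide and reductive elimination give the ynone at room temperature, mild enough to leave the propargylic CH2 unisomerised.

**Step 7**
Reactants: 12 3-methoxycyclohex-2-en-1-one; 13 4-(benzyloxy)benzyl bromide
Product: 15 rac-6-[4-(benzyloxy)benzyl]-3-methoxycyclohex-2-en-1-one, via lithium dienolate 14 (not isolated)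
Conditions: LiN(i-Pr)2 (1.1 equiv), THF, −78 °C, 45 min; 13 (1.05 equiv), −78 °C → rt
Reagents that add atoms: none
Why: Stork–Danheiser alkylation, in which kinetic deprotonation of the vinylogous ester occurs at the α′-carbon C6 and the cross-conjugated enolate 14 is C-alkylated by the benzylic bromide, creating a racemic centre that step 8 erases.

**Step 8**
Reactants: 15 rac-6-[4-(benzyloxy)benzyl]-3-methoxycyclohex-2-en-1-one
Product: 17 4-[4-(benzyloxy)benzyl]-1-methoxy-3-(trimethylsilyloxy)cyclohexa-1,3-diene, via lithium dienolate 16 (not isolated)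
Conditions: LiN(i-Pr)2 (1.2 equiv), THF, −78 °C, 1 h; Me3SiCl (1.5 equiv), −78 → 0 °C; evaporation, pentane, filtration under Ar; used at once
Reagents that add atoms: chlorotrimethylsilane, C[Si](C)(C)Cl
Why: Kinetic enolisation again takes the α′-hydrogen (the remaining C6–H), as in the familiar second Stork–Danheiser alkylation, and the hard electrophile Me3SiCl traps enolate 16 on oxygen, which fixes the 1-methoxy-3-silyloxy-1,3-diene with the benzyl group on a diene terminus.

**Step 9**
Reactants: 17 4-[4-(benzyloxy)benzyl]-1-methoxy-3-(trimethylsilyloxy)cyclohexa-1,3-diene; 11 1-[4-(benzyloxy)phenyl]-5-{2-(benzyloxy)-5-[4-(benzyloxy)benzyl]phenyl}pent-2-yn-1-one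
Product: 20 [4-(benzyloxy)phenyl]{3-[4-(benzyloxy)benzyl]-2-(2-{2-(benzyloxy)-5-[4-(benzyloxy)benzyl]phenyl}ethyl)-4-hydroxy-6-methoxyphenyl}methanone, via bicyclo[2.2.2]octadiene adduct 18 (not isolated), via aryl trimethylsilyl ether 19 (not isolated)
Conditions: 17 (2.5 equiv), 11, BHT (2 mol %), mesitylene (1 M), 165 °C, Ar, ethylene vented; then 1 M aq HCl, THF, rt
Reagents that add atoms: none
Why: Normal-electron-demand [4+2] cycloaddition of the doubly donor-substituted diene 17 (reacting through C1 and C4) to the acceptor-substituted triple bond of 11 should give the bicyclo[2.2.2]octa-2,5-diene 18, which at the same temperature loses its saturated two-carbon bridge as ethylene by retro-[4+2] cleavage, an irreversible event driven by aromatisation and escape of the gas. The closest known reaction type is this very one, the Alder–Rickert reaction of 1-alkoxy-3-silyloxycyclohexa-1,3-dienes with acetylenic ketones and esters, which delivers resorcinol monoethers. Ring A is closed in an intermolecular six-membered cycloaddition mode, C1–C4 coming from the diene and C5–C6 from the alkyne, with C4–C5 and C1–C6 as the new bonds. The selectivity required is regiochemical: the C1 methoxy and C3 silyloxy groups both raise the HOMO coefficient at C4, the carbonyl group puts the largest LUMO coefficient on the alkyne carbon bearing the CH2CH2 chain, and because both orientations are about equally crowded this electronic match should decide, setting the aroyl group ortho to OMe and para to the silyloxy group. No stereocentre has to be controlled, since the two bridgehead centres of racemic 18 become sp2 carbons in 19. Dilute acid then cleaves only the aryl O–SiMe3 bond of 19 (and returns surplus 17 to enone 15), leaving the methyl ether, the four benzyl ethers and the ketone untouched.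

**Step 10**
Reactants: 20 [4-(benzyloxy)phenyl]{3-[4-(benzyloxy)benzyl]-2-(2-{2-(benzyloxy)-5-[4-(benzyloxy)benzyl]phenyl}ethyl)-4-hydroxy-6-methoxyphenyl}methanone
Product: 22 2,4-bis[4-(benzyloxy)benzyl]-3-(2-{2-(benzyloxy)-5-[4-(benzyloxy)benzyl]phenyl}ethyl)-5-methoxyphenol, via benzhydrol 21 (not isolated)
Conditions: Et3SiH (5 equiv), CF3CO2H (10 equiv), CH2Cl2, 0 °C → rt
Reagents that add atoms: none
Why: Ionic hydrogenation (Kursanov–Parnes reduction), in which the protonated diaryl ketone takes hydride from the silane to give benzhydrol 21, this ionises to a cation stabilised by the para-OH and ortho-OMe of ring A and by the para-benzyloxy ring, and a second hydride gives the CH2 group, the excess silane outrunning Friedel–Crafts capture and any benzyl ether lost on the way being of no consequence because step 11 removes all four.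

**Step 11**
Reactants: 22 2,4-bis[4-(benzyloxy)benzyl]-3-(2-{2-(benzyloxy)-5-[4-(benzyloxy)benzyl]phenyl}ethyl)-5-methoxyphenol
Product: 23 3-{2-[2-hydroxy-5-(4-hydroxybenzyl)phenyl]ethyl}-2,4-bis(4-hydroxybenzyl)-5-methoxyphenol (CNP0134121.0)
Conditions: H2 (1 atm), 10% Pd/C, EtOAc–MeOH, rt
Reagents that add atoms: none
Why: Catalytic hydrogenolysis of the four O-benzyl groups, under which the aryl–CH2–aryl and aryl–CH2CH2–aryl carbon–carbon bonds and the aryl methyl ether are not cleaved, so the product should be the target.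

**Compound list**
1 | bisphenol F (4,4'-methylenediphenol) | Oc1ccc(Cc2ccc(O)cc2)cc1 | starting material
2 | 2-hydroxy-5-(4-hydroxybenzyl)benzaldehyde | O=Cc1cc(Cc2ccc(O)cc2)ccc1O | intermediate
3 | 2-(benzyloxy)-5-[4-(benzyloxy)benzyl]benzaldehyde | O=Cc1cc(Cc2ccc(OCc3ccccc3)cc2)ccc1OCc1ccccc1 | intermediate
4 | {2-(benzyloxy)-5-[4-(benzyloxy)benzyl]phenyl}methanol | OCc1cc(Cc2ccc(OCc3ccccc3)cc2)ccc1OCc1ccccc1 | intermediate
5 | 1-(benzyloxy)-4-[4-(benzyloxy)benzyl]-2-(bromomethyl)benzene | BrCc1cc(Cc2ccc(OCc3ccccc3)cc2)ccc1OCc1ccccc1 | intermediate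
6 | 1-(trimethylsilyl)propyne | CC#C[Si](C)(C)C | starting material
7 | 3-(trimethylsilyl)prop-2-ynyllithium | [Li]CC#C[Si](C)(C)C | intermediate
8 | {4-[2-(benzyloxy)-5-(4-(benzyloxy)benzyl)phenyl]but-1-yn-1-yl}trimethylsilane | C[Si](C)(C)C#CCCc1cc(Cc2ccc(OCc3ccccc3)cc2)ccc1OCc1ccccc1 | intermediate
9 | 1-(benzyloxy)-4-[4-(benzyloxy)benzyl]-2-(but-3-yn-1-yl)benzene | C#CCCc1cc(Cc2ccc(OCc3ccccc3)cc2)ccc1OCc1ccccc1 | intermediate
10 | 4-(benzyloxy)benzoyl chloride | O=C(Cl)c1ccc(OCc2ccccc2)cc1 | starting material
11 | 1-[4-(benzyloxy)phenyl]-5-{2-(benzyloxy)-5-[4-(benzyloxy)benzyl]phenyl}pent-2-yn-1-one | O=C(C#CCCc1cc(Cc2ccc(OCc3ccccc3)cc2)ccc1OCc1ccccc1)c1ccc(OCc2ccccc2)cc1 | intermediate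
12 | 3-methoxycyclohex-2-en-1-one | COC1=CC(=O)CCC1 | starting material
13 | 4-(benzyloxy)benzyl bromide | BrCc1ccc(OCc2ccccc2)cc1 | starting material
14 | lithium 5-methoxycyclohexa-1,5-dien-1-olate (α′-enolate of 12) | [Li+].COC1=CC([O-])=CCC1 | intermediate
15 | rac-6-[4-(benzyloxy)benzyl]-3-methoxycyclohex-2-en-1-one | COC1=CC(=O)C(Cc2ccc(OCc3ccccc3)cc2)CC1 | intermediate
16 | lithium 2-[4-(benzyloxy)benzyl]-5-methoxycyclohexa-1,5-dien-1-olate (α′-enolate of 15) | [Li+].COC1=CC([O-])=C(Cc2ccc(OCc3ccccc3)cc2)CC1 | intermediate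
17 | 4-[4-(benzyloxy)benzyl]-1-methoxy-3-(trimethylsilyloxy)cyclohexa-1,3-diene | COC1=CC(O[Si](C)(C)C)=C(Cc2ccc(OCc3ccccc3)cc2)CC1 | intermediate
18 | racemic bicyclo[2.2.2]octa-2,5-diene adduct (bridgeheads: C1 OMe and C4 4-benzyloxybenzyl; bridges: C2H=C3(OSiMe3), C5(CH2CH2Ar)=C6(aroyl), CH2CH2) | COC12CCC(Cc3ccc(OCc4ccccc4)cc3)(C(O[Si](C)(C)C)=C1)C(CCc1cc(Cc3ccc(OCc4ccccc4)cc3)ccc1OCc1ccccc1)=C2C(=O)c1ccc(OCc3ccccc3)cc1 | intermediate
19 | trimethylsilyl ether of 20 (ring A aromatic, C3 OSiMe3) | COc1cc(O[Si](C)(C)C)c(Cc2ccc(OCc3ccccc3)cc2)c(CCc2cc(Cc3ccc(OCc4ccccc4)cc3)ccc2OCc2ccccc2)c1C(=O)c1ccc(OCc2ccccc2)cc1 | intermediate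
20 | [4-(benzyloxy)phenyl]{3-[4-(benzyloxy)benzyl]-2-(2-{2-(benzyloxy)-5-[4-(benzyloxy)benzyl]phenyl}ethyl)-4-hydroxy-6-methoxyphenyl}methanone | COc1cc(O)c(Cc2ccc(OCc3ccccc3)cc2)c(CCc2cc(Cc3ccc(OCc4ccccc4)cc3)ccc2OCc2ccccc2)c1C(=O)c1ccc(OCc2ccccc2)cc1 | intermediate
21 | racemic benzhydrol, the secondary alcohol corresponding to ketone 20 | COc1cc(O)c(Cc2ccc(OCc3ccccc3)cc2)c(CCc2cc(Cc3ccc(OCc4ccccc4)cc3)ccc2OCc2ccccc2)c1C(O)c1ccc(OCc2ccccc2)cc1 | intermediate
22 | 2,4-bis[4-(benzyloxy)benzyl]-3-(2-{2-(benzyloxy)-5-[4-(benzyloxy)benzyl]phenyl}ethyl)-5-methoxyphenol | COc1cc(O)c(Cc2ccc(OCc3ccccc3)cc2)c(CCc2cc(Cc3ccc(OCc4ccccc4)cc3)ccc2OCc2ccccc2)c1Cc1ccc(OCc2ccccc2)cc1 | intermediate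
23 | 3-{2-[2-hydroxy-5-(4-hydroxybenzyl)phenyl]ethyl}-2,4-bis(4-hydroxybenzyl)-5-methoxyphenol (CNP0134121.0) | COc1cc(O)c(Cc2ccc(O)cc2)c(CCc2cc(Cc3ccc(O)cc3)ccc2O)c1Cc1ccc(O)cc1 | target

**Step count**
- Total step count: 11.
- Longest linear sequence: 9 steps (steps 1–6, then 9–11). The diene branch (steps 7–8) joins at step 9.

**Steps most likely to fail**

*Step 9.*
- Risk: bond formation between a fully substituted diene terminus and an internal alkyne activated by a single, donor-substituted aroyl group may be too slow. 1,5-Hydrogen shift, desilylation or polymerisation of the diene could then consume 17 before cycloaddition.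
- Fallback: it keeps the same ring construction but uses a smaller and more electrophilic activating group, and attaches the last aryl ring afterwards. It sets out from 9 and uses 17.
- Deprotonation of 9 with n-BuLi in THF at −78 °C gives the lithium acetylide F1. Formylation with DMF and a quench into aqueous KH2PO4 should give 5-{2-(benzyloxy)-5-[4-(benzyloxy)benzyl]phenyl}pent-2-ynal F2.
- Heating F2 with 17 in toluene or xylene, at a lower temperature than the ynone needs, should lead through the bicyclo[2.2.2]octadiene carbaldehyde F3 to the silylated benzaldehyde F4. Dilute HCl then gives the hydroxy aldehyde F5.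
- Commercial 4-(benzyloxy)phenylmagnesium bromide (3 equiv, the first being consumed by the phenol) in THF adds to F5. The sequence comes back to the route at 21, which the conditions of step 10 carry on to 22.

*Step 8.*
- Risk: proton abstraction at the γ-carbon of the vinylogous ester may compete with removal of the hindered tertiary α′-hydrogen. The trimethylsilyl group may also be lost by hydrolysis during isolation of a diene that can be neither distilled nor chromatographed.
- Fallback: it fixes the enol double bond by hydride delivery instead of deprotonation. It sets out from 14, made from 12 as in step 7.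
- Addition of 14 to commercial 4-(benzyloxy)benzaldehyde at −78 °C gives the aldol F6 (mixture of racemic diastereomers). MsCl and Et3N convert it into the mesylate F7, and DBU eliminates this to (E)-6-[4-(benzyloxy)benzylidene]-3-methoxycyclohex-2-en-1-one F8.
- 1,4-Hydrosilylation with Et3SiH and RhCl(PPh3)3 (1 mol %) in THF at 50 °C should place hydride on the exocyclic benzylidene carbon. This enone is locked s-cis, and the methoxy-bearing enone carbon is far less electrophilic. The product should be the triethylsilyl dienol ether F9, which is sturdier and can be filtered through Et3N-deactivated silica.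
- Under the thermal conditions of step 9, F9 and 11 should pass through the triethylsilyl adduct F10 and the aryl triethylsilyl ether F11. HCl in THF–MeOH cleaves the latter, and the sequence comes back to the route at 20.

*Step 10.*
- Risk: hydride transfer to a ketone flanked by two ortho substituents and twisted out of conjugation may be slow in acid. Acidolysis of benzyl ethers with C-benzylation, or seven-membered Friedel–Crafts closure of the benzhydryl cation onto ring B, could then compete.
- Fallback: it avoids the free cation. It sets out from 20.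
- LiAlH4 in refluxing THF reduces the ketone to 21, which is now isolated. H2 over 10% Pd/C in EtOH–AcOH removes the doubly benzylic hydroxyl group together with the four O-benzyl groups in one operation.
- The sequence comes back to the route at 23 and bypasses 22. It needs no compound that the list lacks (none F0).

**Further compounds**
F1 | step 9 | lithium acetylide of 9 | [Li]C#CCCc1cc(Cc2ccc(OCc3ccccc3)cc2)ccc1OCc1ccccc1
F2 | step 9 | 5-{2-(benzyloxy)-5-[4-(benzyloxy)benzyl]phenyl}pent-2-ynal | O=CC#CCCc1cc(Cc2ccc(OCc3ccccc3)cc2)ccc1OCc1ccccc1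
F3 | step 9 | racemic bicyclo[2.2.2]octa-2,5-diene carbaldehyde (as 18, CHO in place of aroyl) | COC12CCC(Cc3ccc(OCc4ccccc4)cc3)(C(O[Si](C)(C)C)=C1)C(CCc1cc(Cc3ccc(OCc4ccccc4)cc3)ccc1OCc1ccccc1)=C2C=O
F4 | step 9 | trimethylsilyl ether of F5 | COc1cc(O[Si](C)(C)C)c(Cc2ccc(OCc3ccccc3)cc2)c(CCc2cc(Cc3ccc(OCc4ccccc4)cc3)ccc2OCc2ccccc2)c1C=O
F5 | step 9 | 3-[4-(benzyloxy)benzyl]-2-(2-{2-(benzyloxy)-5-[4-(benzyloxy)benzyl]phenyl}ethyl)-4-hydroxy-6-methoxybenzaldehyde | COc1cc(O)c(Cc2ccc(OCc3ccccc3)cc2)c(CCc2cc(Cc3ccc(OCc4ccccc4)cc3)ccc2OCc2ccccc2)c1C=O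
F6 | step 8 | 6-{[4-(benzyloxy)phenyl](hydroxy)methyl}-3-methoxycyclohex-2-en-1-one (mixture of racemic diastereomers) | COC1=CC(=O)C(C(O)c2ccc(OCc3ccccc3)cc2)CC1
F7 | step 8 | methanesulfonate of F6 (mixture of racemic diastereomers) | COC1=CC(=O)C(C(OS(C)(=O)=O)c2ccc(OCc3ccccc3)cc2)CC1
F8 | step 8 | (E)-6-[4-(benzyloxy)benzylidene]-3-methoxycyclohex-2-en-1-one | COC1=CC(=O)/C(=C/c2ccc(OCc3ccccc3)cc2)CC1
F9 | step 8 | 4-[4-(benzyloxy)benzyl]-1-methoxy-3-(triethylsilyloxy)cyclohexa-1,3-diene | COC1=CC(O[Si](CC)(CC)CC)=C(Cc2ccc(OCc3ccccc3)cc2)CC1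
F10 | step 8 | racemic bicyclo[2.2.2]octa-2,5-diene adduct (as 18, OSiEt3 in place of OSiMe3) | COC12CCC(Cc3ccc(OCc4ccccc4)cc3)(C(O[Si](CC)(CC)CC)=C1)C(CCc1cc(Cc3ccc(OCc4ccccc4)cc3)ccc1OCc1ccccc1)=C2C(=O)c1ccc(OCc3ccccc3)cc1
F11 | step 8 | triethylsilyl ether of 20 | COc1cc(O[Si](CC)(CC)CC)c(Cc2ccc(OCc3ccccc3)cc2)c(CCc2cc(Cc3ccc(OCc4ccccc4)cc3)ccc2OCc2ccccc2)c1C(=O)c1ccc(OCc2ccccc2)cc1
F0 | step 10 | none | none
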